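**Strategy**

The only stereocentre of the target is C2 of the oxirane ring, a quaternary carbon that carries the benzene ring, the CH2O ester arm and the unsubstituted ring CH2. The plan cuts out that ring methylene: its two bonds, C2–CH2 and O–CH2, are formed in one operation by catalytic enantioselective methylene transfer from dimethyloxosulfonium methylide to an aryl ketone, which closes the three-membered ring and sets C2. The ketone is an α-silyloxy acetophenone in which the ortho phenol oxygen and the CH2O oxygen both carry triisopropylsilyl groups and the para formyl group is masked as vinyl. Three steps lead to it and two steps (silyl-to-acyl exchange, ozonolysis) follow.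

Key step: step 4

Remark on the chemistry: which antipode of the LaLi3(binaphthoxide)3 catalyst gives the (R)-oxirane with this ketone cannot be predicted from methyl ketones and is fixed by a pilot run; both oxygens carry the same TIPS group because it does not chelate lanthanum, resists O-to-O silyl transfer, and goes on and comes off in one operation each.

**Route**

Step 1
Reactants: 1 1-(4-bromo-2-hydroxyphenyl)ethanone; 2 potassium vinyltrifluoroborate
Product: 3 1-(2-hydroxy-4-vinylphenyl)ethanone
Conditions: PdCl2(dppf)·CH2Cl2 (3 mol %), Cs2CO3, THF/H2O (9:1), 80 °C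
Reagents that add atoms: none
Why: Suzuki–Miyaura coupling of a potassium organotrifluoroborate: the C–Br bond para to the acetyl group adds readily to the palladium catalyst, the free phenol is tolerated as its caesium salt, and placing this step first keeps the later silyl ethers away from hot aqueous base.

Step 2
Reactants: 3 1-(2-hydroxy-4-vinylphenyl)ethanone
Product: 4 triisopropyl({1-[2-(triisopropylsilyloxy)-4-vinylphenyl]vinyl}oxy)silane
Conditions: TIPSOTf (2.4 equiv), Et3N, CH2Cl2, 0 °C → rt
Reagents that add atoms: triisopropylsilyl trifluoromethanesulfonate, CC(C)[Si](C(C)C)(C(C)C)OS(=O)(=O)C(F)(F)F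
Why: Silylation with a silyl triflate and a tertiary amine: the phenol is O-silylated and the methyl ketone is converted into its only possible (terminal) silyl enol ether in the same flask, while the excess amine scavenges triflic acid so that the styrene is left alone.

Step 3
Reactants: 4 triisopropyl({1-[2-(triisopropylsilyloxy)-4-vinylphenyl]vinyl}oxy)silane
Product: 6 2-(triisopropylsilyloxy)-1-[2-(triisopropylsilyloxy)-4-vinylphenyl]ethanone, via silyloxyoxirane 5 (not isolated)
Conditions: mCPBA (1.05 equiv), NaHCO3, CH2Cl2, −20 °C → rt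
Reagents that add atoms: 3-chloroperoxybenzoic acid (mCPBA), OOC(=O)c1cccc(Cl)c1
Why: Rubottom oxidation: the electron-rich enol ether is epoxidised by the peracid much faster than the styrene, and the 2-silyloxyoxirane 5 opens to a benzylic oxocarbenium ion in which the silyl group shifts 1,4 onto the new oxygen, so that the α-silyloxy ketone forms directly and the transient stereocentre of 5 disappears.

Step 4
Reactants: 6 2-(triisopropylsilyloxy)-1-[2-(triisopropylsilyloxy)-4-vinylphenyl]ethanone; 7 trimethylsulfoxonium iodide
Product: 10 (R)-2-[(triisopropylsilyloxy)methyl]-2-[2-(triisopropylsilyloxy)-4-vinylphenyl]oxirane, via dimethyloxosulfonium methylide 8 (not isolated), via sulfoxonium betaine 9 (not isolated)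
Conditions: 7, NaH, THF, reflux, then filtered; ylide solution (1.2 equiv) added to 6, LaLi3(binaphthoxide)3 (5 mol %, the enantiomer that delivers (R)-10), [2,4,6-(MeO)3C6H2]3P=O (5 mol %), MS 5Å, THF, rt
Reagents that add atoms: none
Why: Catalytic asymmetric Corey–Chaykovsky epoxidation, whose closest precedent is the same LaLi3(binaphthoxide)3/triarylphosphine oxide system on aryl methyl ketones: the ketone is bound at lanthanum, the ylide 8 at a lithium binaphthoxide site, and the ylide carbon adds to the carbonyl carbon (C2–CH2 bond) to give betaine 9. The alkoxide oxygen then displaces dimethyl sulfoxide from that CH2 in a 3-exo-tet closure (O–CH2 bond), which forms the oxirane, the only ring made. The new quaternary stereocentre C2 is set by the catalyst alone, the (R) product requiring delivery of CH2 to the Re face of the carbonyl (ranking O > CH2OSi > aryl). The step needs enantiofacial selectivity, that is, the catalyst must tell the twisted ortho-silyloxyaryl group from the CH2OSi arm; this has not been shown beyond methyl ketones and is the one real uncertainty of the route, and both oxygens are capped as bulky, non-chelating TIPS ethers so that the ketone binds through its carbonyl oxygen only. Chemoselectivity is secured by substrate and reagent: the stabilised ylide is too weak a base to enolise the ketone or to attack silicon, it ignores the styrene, TIPS resists O-to-O transfer to the betaine alkoxide, and with 1.2 equiv at room temperature a second methylene transfer to the oxetane should not set in.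

Step 5
Reactants: 10 (R)-2-[(triisopropylsilyloxy)methyl]-2-[2-(triisopropylsilyloxy)-4-vinylphenyl]oxirane; 11 isovaleric anhydride
Product: 12 (R)-{2-[2-(3-methylbutanoyloxy)-4-vinylphenyl]oxiran-2-yl}methyl 3-methylbutanoate
Conditions: 11 (5 equiv), DMAP (0.2 equiv), THF, −20 °C; Bu4NF (1 M in THF, 2.4 equiv, slow addition), −20 °C → rt
Reagents that add atoms: none
Why: Fluoride-promoted exchange of silyl ethers for esters (desilylative acylation): fluoride cleaves the aryl O–Si bond and then the primary O–Si bond, each oxyanion is acylated by the excess anhydride as it is released so that no ortho-phenoxide lingers beside the oxirane, and a primary alkoxide that escapes could only undergo a degenerate Payne rearrangement that returns the same enantiomer, so C2 keeps its configuration.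

Step 6
Reactants: 12 (R)-{2-[2-(3-methylbutanoyloxy)-4-vinylphenyl]oxiran-2-yl}methyl 3-methylbutanoate
Product: 14 (R)-{2-[4-formyl-2-(3-methylbutanoyloxy)phenyl]oxiran-2-yl}methyl 3-methylbutanoate, via secondary ozonide 13 (not isolated)
Conditions: O3, CH2Cl2, −78 °C; then PPh3, −78 °C → rt
Reagents that add atoms: ozone, [O-][O+]=O
Why: Ozonolysis with reductive work-up: the terminal styrene is the only group of 12 that reacts with ozone at −78 °C, the esters, the oxirane and the acceptor-substituted benzene ring being inert, and the anhydrous neutral conditions spare the acid-sensitive benzylic oxirane and the aryl ester while the stereocentre is not touched.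

**Compound list**

1 | 1-(4-bromo-2-hydroxyphenyl)ethanone | CC(=O)c1ccc(Br)cc1O | starting material
2 | potassium vinyltrifluoroborate | C=C[B-](F)(F)F.[K+] | starting material
3 | 1-(2-hydroxy-4-vinylphenyl)ethanone | CC(=O)c1ccc(C=C)cc1O | intermediate
4 | triisopropyl({1-[2-(triisopropylsilyloxy)-4-vinylphenyl]vinyl}oxy)silane | C=C(O[Si](C(C)C)(C(C)C)C(C)C)c1ccc(C=C)cc1O[Si](C(C)C)(C(C)C)C(C)C | intermediate
5 | 2-(triisopropylsilyloxy)-2-[2-(triisopropylsilyloxy)-4-vinylphenyl]oxirane (racemic, not isolated) | CC(C)[Si](C(C)C)(C(C)C)OC1(c2ccc(C=C)cc2O[Si](C(C)C)(C(C)C)C(C)C)CO1 | intermediate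
6 | 2-(triisopropylsilyloxy)-1-[2-(triisopropylsilyloxy)-4-vinylphenyl]ethanone | CC(C)[Si](C(C)C)(C(C)C)OCC(=O)c1ccc(C=C)cc1O[Si](C(C)C)(C(C)C)C(C)C | intermediate
7 | trimethylsulfoxonium iodide | C[S+](C)(C)=O.[I-] | starting material
8 | dimethyloxosulfonium methylide (THF solution, not isolated) | [CH2-][S+](C)(C)=O | intermediate
9 | (2S)-1-(dimethyloxosulfonio)-3-(triisopropylsilyloxy)-2-[2-(triisopropylsilyloxy)-4-vinylphenyl]propan-2-olate (betaine, bound to the catalyst, not isolated) | CC(C)[Si](C(C)C)(C(C)C)OC[C@@]([O-])(c1ccc(C=C)cc1O[Si](C(C)C)(C(C)C)C(C)C)C[S+](C)(C)=O | intermediate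
10 | (R)-2-[(triisopropylsilyloxy)methyl]-2-[2-(triisopropylsilyloxy)-4-vinylphenyl]oxirane | CC(C)[Si](C(C)C)(C(C)C)OC[C@@]1(c2ccc(C=C)cc2O[Si](C(C)C)(C(C)C)C(C)C)CO1 | intermediate
11 | isovaleric anhydride (3-methylbutanoic anhydride) | CC(C)CC(=O)OC(=O)CC(C)C | starting material
12 | (R)-{2-[2-(3-methylbutanoyloxy)-4-vinylphenyl]oxiran-2-yl}methyl 3-methylbutanoate | CC(C)CC(=O)OC[C@@]1(c2ccc(C=C)cc2OC(=O)CC(C)C)CO1 | intermediate
13 | (R)-{2-[2-(3-methylbutanoyloxy)-4-(1,2,4-trioxolan-3-yl)phenyl]oxiran-2-yl}methyl 3-methylbutanoate (secondary ozonide, both epimers at the trioxolane carbon, not isolated) | CC(C)CC(=O)OC[C@@]1(c2ccc(C3OCOO3)cc2OC(=O)CC(C)C)CO1 | intermediate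
14 | (R)-{2-[4-formyl-2-(3-methylbutanoyloxy)phenyl]oxiran-2-yl}methyl 3-methylbutanoate (CNP0274578.1) | CC(C)CC(=O)OC[C@@]1(c2ccc(C=O)cc2OC(=O)CC(C)C)CO1 | target

**Step count and risks**

Total step count: 6. Longest linear sequence: 6 steps (1 → 3 → 4 → 6 → 10 → 12 → 14).

Steps most likely to fail:

1. Step 4. The catalyst may discriminate poorly between the two carbonyl faces when the second ketone substituent is a CH2OSi arm instead of a methyl group, or it may turn over so slowly at the hindered carbonyl that the uncatalysed racemic addition competes. The fallback sets out from 6 and comes back at 12. Wittig methylenation of 6 (Ph3PCH3Br, KOtBu, THF, 0 °C → rt) should give triisopropyl({2-[2-(triisopropylsilyloxy)-4-vinylphenyl]prop-2-en-1-yl}oxy)silane F1. Acidic fluoride (aqueous HF, MeCN, 0 °C), which cleaves an alkyl silyl ether in preference to an aryl silyl ether, should give 2-[2-(triisopropylsilyloxy)-4-vinylphenyl]prop-2-en-1-ol F2. Sharpless asymmetric epoxidation (Ti(OiPr)4, L-(+)-diisopropyl tartrate, t-BuOOH, MS 4Å, CH2Cl2, −20 °C) is directed by the allylic hydroxyl and so ignores the styrene. By the usual facial rule it should give (S)-{2-[2-(triisopropylsilyloxy)-4-vinylphenyl]oxiran-2-yl}methanol F3, which has the same spatial arrangement as 10; the descriptor changes only because CH2OH ranks below the ring CH2. F3 is then treated under the conditions of step 5, where the free hydroxyl and the liberated phenoxide are both acylated, and the route is rejoined at 12.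

2. Step 5. The ortho-phenoxide set free by fluoride may open the benzylic oxirane through an ortho-quinone methide, which would also erase C2, before it is acylated. The fallback sets out from 10 and comes back at 14; it reverses the order of the last two operations so that the phenoxide arises only on a ring already deactivated by the formyl group para to the oxirane-bearing carbon. Ozonolysis of 10 (O3, CH2Cl2, −78 °C; then PPh3) should pass through (R)-2-[(triisopropylsilyloxy)methyl]-2-[2-(triisopropylsilyloxy)-4-(1,2,4-trioxolan-3-yl)phenyl]oxirane F4 and give (R)-3-(triisopropylsilyloxy)-4-{2-[(triisopropylsilyloxy)methyl]oxiran-2-yl}benzaldehyde F5. Fluoride in the presence of 11 and DMAP (as in step 5) should then give 14 directly.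

3. Step 3. The peracid may also epoxidise the styrene, or the silyl group may be lost from the primary oxygen during the rearrangement. The fallback sets out from 1 and comes back at 6; it carries out the oxidation before any vinyl group exists. Double silylation of 1 (TIPSOTf, Et3N, CH2Cl2) should give ({1-[4-bromo-2-(triisopropylsilyloxy)phenyl]vinyl}oxy)triisopropylsilane F6. Rubottom oxidation (mCPBA, NaHCO3, CH2Cl2) should pass through 2-[4-bromo-2-(triisopropylsilyloxy)phenyl]-2-(triisopropylsilyloxy)oxirane F7 and give 1-[4-bromo-2-(triisopropylsilyloxy)phenyl]-2-(triisopropylsilyloxy)ethanone F8. Stille coupling with tributyl(vinyl)stannane (Pd(PPh3)4, toluene, 90 °C), which needs no base and so leaves the silyl ethers and the α-silyloxy ketone alone, should then give 6.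

**Further compounds**

F1 | step 4 | triisopropyl({2-[2-(triisopropylsilyloxy)-4-vinylphenyl]prop-2-en-1-yl}oxy)silane | C=C(CO[Si](C(C)C)(C(C)C)C(C)C)c1ccc(C=C)cc1O[Si](C(C)C)(C(C)C)C(C)C
F2 | step 4 | 2-[2-(triisopropylsilyloxy)-4-vinylphenyl]prop-2-en-1-ol | C=C(CO)c1ccc(C=C)cc1O[Si](C(C)C)(C(C)C)C(C)C
F3 | step 4 | (S)-{2-[2-(triisopropylsilyloxy)-4-vinylphenyl]oxiran-2-yl}methanol | OC[C@@]1(c2ccc(C=C)cc2O[Si](C(C)C)(C(C)C)C(C)C)CO1
F4 | step 5 | (R)-2-[(triisopropylsilyloxy)methyl]-2-[2-(triisopropylsilyloxy)-4-(1,2,4-trioxolan-3-yl)phenyl]oxirane | CC(C)[Si](C(C)C)(C(C)C)OC[C@@]1(c2ccc(C3OCOO3)cc2O[Si](C(C)C)(C(C)C)C(C)C)CO1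
F5 | step 5 | (R)-3-(triisopropylsilyloxy)-4-{2-[(triisopropylsilyloxy)methyl]oxiran-2-yl}benzaldehyde | CC(C)[Si](C(C)C)(C(C)C)OC[C@@]1(c2ccc(C=O)cc2O[Si](C(C)C)(C(C)C)C(C)C)CO1
F6 | step 3 | ({1-[4-bromo-2-(triisopropylsilyloxy)phenyl]vinyl}oxy)triisopropylsilane | C=C(O[Si](C(C)C)(C(C)C)C(C)C)c1ccc(Br)cc1O[Si](C(C)C)(C(C)C)C(C)C
F7 | step 3 | 2-[4-bromo-2-(triisopropylsilyloxy)phenyl]-2-(triisopropylsilyloxy)oxirane (racemic) | CC(C)[Si](C(C)C)(C(C)C)OC1(c2ccc(Br)cc2O[Si](C(C)C)(C(C)C)C(C)C)CO1
F8 | step 3 | 1-[4-bromo-2-(triisopropylsilyloxy)phenyl]-2-(triisopropylsilyloxy)ethanone | CC(C)[Si](C(C)C)(C(C)C)OCC(=O)c1ccc(Br)cc1O[Si](C(C)C)(C(C)C)C(C)C
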